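The numbers in the tables are simulated for an exercise; scatter was added.

**Points per mol%.** One mol% of free catalyst is my unit here: both runs start at [substrate] = 0.22 M and differ in loading. The north-west run is the asked flask, followed so far.

common to all: substrate 0.22 M
- north-west: free catalyst 0.75 mol%; the very flask that is asked about, followed so far
- west: free catalyst 0.5 mol%; run made earlier
- flask: free catalyst 0.75 mol%; time 15 d

| run | time / d | substrate / % | target / % |
|---|---|---|---|
| north-west | 0.625 | 53.1 | 2.4 |
| north-west | 1.67 | 18.9 | 6.3 |
| north-west | 3.00 | 4.5 | 8.2 |
| north-west | 5.00 | 0.4 | 8.3 |
| west | 4.00 | 2.0 | 5.2 |
| west | 8.00 | 0 | 5.8 |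
| west | 12.0 | 0.6 | 5.1 |
| west | 15.0 | 1.0 | 5.6 |

(readings scatter by 0.5 percentage points)

- at 15 d, what has stopped the reaction, if anything has (no working catalyst is left / it is still moving / all of the substrate has reacted)
- conversion of substrate at 15 d
- amount of target at 15 d, in percent of the substrate charged

- what was read earlier has a scatter of 0.5 percentage points, one standard deviation
- the reaction counts as stopped when no species that holds the substrate changes by six tenths of a point or more over the second half of the time

**Odd pair.** After 3.00 d the north-west run has 4.5 % of its substrate left, yet target stands at 8.2 %. Its first reading gives a substrate half-life of 0.684 d. That pace carried to 4.00 d leaves 1.74 %, and the west run, with less catalyst, reads 2.0 %. So loading leaves the fall of substrate unchanged within the scatter, but target is lower in the west run.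

**Yield per mol%.** The west target readings average 5.42 % and stay level up to 15.0 d. Divided by the west loading, that gives the ratio 10.8, my yield per mol%, a selectivity per unit of loading. The north-west run's last reading gives 11.1. I therefore read target as a share of the substrate that falls, a share that grows with loading.

**My reckoning.** For the flask, 15 d is 21.9 half-lives, so I expect the substrate to have reacted completely, with target at 8.14 %.

**The flask.** The forecast, “Target yield thus scales with loading”, commits at 15 d to this end, all of the substrate has reacted, with 100 % conversion and 8.3 % of target, above my figure. In the flask at 15 d, all of the substrate has reacted, with conversion >99.9 % and target 8.26 %.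

    substrate → intermediate (k = 0.0421 /h)
    intermediate → decomposed reagent (k = 0.108 /h)
    2 free catalyst → spent catalyst (k = 0.963 /M/h)
    free catalyst + intermediate → free catalyst + target (k = 6.47 /M/h)

**Lower loading.** My yield per mol% gives a figure 0.12 percentage points short of the flask. On the neighbour flask, with 0.3 mol% of free catalyst and the other charges held, it gives 3.26 %. That neighbour reaches 3.66 % of target, 0.40 points above the reckoning. After 15.0 d, free catalyst stands at 46.6 % of its charge in the flask and at 68.6 % in the neighbour.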